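Ring C is opened at its two bonds to ring A, O1–C8a and C4–C4a. Ring A then arrives as aryne 21 (C4a≡C8a) and ring B with C2, C3, C4 and O1 as the 2-arylacrylic acid 20. In one operation the carboxylate oxygen adds to C8a, the acyl carbon migrates to C4a (formal aryne insertion into the acid C–O bond) and the phenoxide closes ring C by oxa-Michael addition. The step exploits the C5 oxygen beside C4a: it polarises the aryne so that oxygen enters at C8a and the acyl group at C4a, which also places the prenyl group at C6. C3–OH is set afterwards by asymmetric enolate hydroxylation.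

Key step: step 13

Assumption: the facial sense of the camphor-derived oxaziridine on enolate 24 is taken by analogy from 2-substituted 1-tetralone and 3-benzylchroman-4-one enolates; if the (+)-reagent should give the (3S)-alcohol, its enantiomer from (1R)-camphorsulfonic acid is used in the same way.

**Ring A fragment (steps 1–7)**

Step 1
Reactants: 1 phloroglucinol
Product: 2 3,5-bis(methoxymethoxy)phenol
Conditions: MOMCl (2 equiv), i-Pr2NEt, DMF, 0 °C to rt; chromatography
Reagents that add atoms: chloromethyl methyl ether, COCCl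
Why: O-alkylation of two of the three equivalent phenols (acetal protection), the bis-ether being separated from the mono- and tris-ethers, which can be recycled.

Step 2
Reactants: 2 3,5-bis(methoxymethoxy)phenol
Product: 3 [3,5-bis(methoxymethoxy)phenoxy]tri(propan-2-yl)silane
Conditions: TIPSCl, imidazole, DMF, rt
Reagents that add atoms: chlorotri(propan-2-yl)silane, CC(C)[Si](Cl)(C(C)C)C(C)C
Why: Silyl ether formation puts a bulky, non-coordinating group on the third oxygen so that it cannot direct the lithiation of step 3.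

Step 3
Reactants: 3 [3,5-bis(methoxymethoxy)phenoxy]tri(propan-2-yl)silane
Product: 5 [3,5-bis(methoxymethoxy)-4-(3-methylbut-2-en-1-yl)phenoxy]tri(propan-2-yl)silane, via aryllithium 4 (not isolated)
Conditions: n-BuLi, TMEDA, THF, 0 °C; CuBr·SMe2 (10 mol %), prenyl bromide, −78 °C to rt
Reagents that add atoms: prenyl bromide (1-bromo-3-methylbut-2-ene), CC(C)=CCBr
Why: Directed ortho-metalation takes place at the C–H flanked by the two chelating MOM ethers, and the copper-assisted SN2 alkylation of the aryl anion at the primary carbon of prenyl bromide should give the linear prenyl arene.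

Step 4
Reactants: 5 [3,5-bis(methoxymethoxy)-4-(3-methylbut-2-en-1-yl)phenoxy]tri(propan-2-yl)silane
Product: 6 3,5-bis(methoxymethoxy)-4-(3-methylbut-2-en-1-yl)phenol
Conditions: Bu4NF, THF, 0 °C
Reagents that add atoms: none
Why: Fluoride-induced cleavage of the aryl silyl ether leaves the MOM ethers and the alkene untouched.

Step 5
Reactants: 6 3,5-bis(methoxymethoxy)-4-(3-methylbut-2-en-1-yl)phenol
Product: 7 3,5-bis(methoxymethoxy)-4-(3-methylbut-2-en-1-yl)phenyl N-(propan-2-yl)carbamate
Conditions: i-PrNCO, Et3N (cat.), CH2Cl2, rt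
Reagents that add atoms: isopropyl isocyanate, CC(C)N=C=O
Why: Base-catalysed addition of the phenol to the isocyanate installs a carbamate that is a strong ortho-director after N-silylation and can later be removed under mild base.

Step 6
Reactants: 7 3,5-bis(methoxymethoxy)-4-(3-methylbut-2-en-1-yl)phenyl N-(propan-2-yl)carbamate
Product: 11 3,5-bis(methoxymethoxy)-4-(3-methylbut-2-en-1-yl)-2-(trimethylsilyl)phenyl N-(propan-2-yl)carbamate, via N-silyl carbamate 8 (not isolated), via aryllithium 9 (not isolated), via N-silyl C-silyl carbamate 10 (not isolated)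
Conditions: TBSOTf, TMEDA, Et2O, 0 °C to rt; n-BuLi, TMEDA, −78 °C; TMSCl, −78 °C to rt; aq NaHSO4
Reagents that add atoms: chlorotrimethylsilane, C[Si](C)(C)Cl
Why: In situ N-silylation turns the carbamate into a tertiary directing group, directed ortho-metalation then occurs at one of the two equivalent positions between carbamate and MOM ether, and the N–Si bond is hydrolysed on work-up after C-silylation.

Step 7
Reactants: 11 3,5-bis(methoxymethoxy)-4-(3-methylbut-2-en-1-yl)-2-(trimethylsilyl)phenyl N-(propan-2-yl)carbamate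
Product: 13 3,5-bis(methoxymethoxy)-4-(3-methylbut-2-en-1-yl)-2-(trimethylsilyl)phenyl trifluoromethanesulfonate, via phenol 12 (not isolated)
Conditions: DBU, Et2NH, MeCN, 40 °C; then PhNTf2, rt
Reagents that add atoms: N-phenylbis(trifluoromethanesulfonimide), O=S(=O)(N(c1ccccc1)S(=O)(=O)C(F)(F)F)C(F)(F)F
Why: E1cB loss of isopropyl isocyanate (scavenged by Et2NH as a urea) frees the phenoxide, which is sulfonylated in the same flask to the 2-silylaryl triflate aryne precursor.

**Ring B fragment (steps 8–12)**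

Step 8
Reactants: 14 1-(2,4-dihydroxyphenyl)ethan-1-one
Product: 15 1-[2,4-dihydroxy-3-(3-methylbut-2-en-1-yl)phenyl]ethan-1-one
Conditions: prenyl bromide, KOH (10% aq), 0 °C to rt; chromatography
Reagents that add atoms: prenyl bromide, CC(C)=CCBr
Why: C-alkylation of the resorcinol-type phenoxide in water favours the carbon between the two oxygens, and the 5-prenyl and O-prenyl isomers are removed by chromatography.

Step 9
Reactants: 15 1-[2,4-dihydroxy-3-(3-methylbut-2-en-1-yl)phenyl]ethan-1-one
Product: 16 1-[2-hydroxy-4-(methoxymethoxy)-3-(3-methylbut-2-en-1-yl)phenyl]ethan-1-one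
Conditions: MOMCl, i-Pr2NEt, CH2Cl2, 0 °C to rt
Reagents that add atoms: chloromethyl methyl ether, COCCl
Why: The 2-OH is locked in a hydrogen bond to the acetyl group, so acetal protection should occur only at the free 4-OH.

Step 10
Reactants: 16 1-[2-hydroxy-4-(methoxymethoxy)-3-(3-methylbut-2-en-1-yl)phenyl]ethan-1-one
Product: 17 1-[2-methoxy-4-(methoxymethoxy)-3-(3-methylbut-2-en-1-yl)phenyl]ethan-1-one
Conditions: MeI, K2CO3, DMF, 50 °C
Reagents that add atoms: iodomethane, CI
Why: Williamson methylation of the chelated phenol under forcing conditions installs the 2'-methoxy group of the target.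

Step 11
Reactants: 17 1-[2-methoxy-4-(methoxymethoxy)-3-(3-methylbut-2-en-1-yl)phenyl]ethan-1-one
Product: 19 1-[2-methoxy-4-(methoxymethoxy)-3-(3-methylbut-2-en-1-yl)phenyl]ethenyl trifluoromethanesulfonate, via potassium enolate 18 (not isolated)
Conditions: KN(SiMe3)2, THF, −78 °C; PhNTf2, −78 °C to 0 °C; used at once
Reagents that add atoms: N-phenylbis(trifluoromethanesulfonimide), O=S(=O)(N(c1ccccc1)S(=O)(=O)C(F)(F)F)C(F)(F)F
Why: Kinetic deprotonation of the methyl ketone and O-sulfonylation of the enolate give the 1-arylvinyl triflate.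

Step 12
Reactants: 19 1-[2-methoxy-4-(methoxymethoxy)-3-(3-methylbut-2-en-1-yl)phenyl]ethenyl trifluoromethanesulfonate
Product: 20 2-[2-methoxy-4-(methoxymethoxy)-3-(3-methylbut-2-en-1-yl)phenyl]prop-2-enoic acid
Conditions: Pd(OAc)2 (5 mol %), dppf, CO (1 atm), Et3N, DMF–H2O, 50 °C; cold dilute citric acid work-up
Reagents that add atoms: carbon monoxide, [C-]#[O+]; water, O
Why: Palladium-catalysed hydroxycarbonylation (oxidative addition of the vinyl triflate to zerovalent palladium, CO insertion, hydrolysis of the acylpalladium) converts the triflate into the α-arylacrylic acid without touching the prenyl group.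

**Assembly (steps 13–15)**

Step 13
Reactants: 20 2-[2-methoxy-4-(methoxymethoxy)-3-(3-methylbut-2-en-1-yl)phenyl]prop-2-enoic acid; 13 3,5-bis(methoxymethoxy)-4-(3-methylbut-2-en-1-yl)-2-(trimethylsilyl)phenyl trifluoromethanesulfonate
Product: 23 rac-5,7-bis(methoxymethoxy)-3-[2-methoxy-4-(methoxymethoxy)-3-(3-methylbut-2-en-1-yl)phenyl]-6-(3-methylbut-2-en-1-yl)-2,3-dihydro-4H-chromen-4-one, via aryne 21 (not isolated), via hydroxy enone 22 (not isolated)
Conditions: 20 (1.3 equiv), 13 (1 equiv), CsF (4 equiv), THF, 125 °C, sealed tube, degassed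
Reagents that add atoms: none
Why: Fluoride removes the silyl group of 13 and expels triflate to give aryne 21; the caesium carboxylate of 20 adds through oxygen to the aryne carbon remote from the neighbouring methoxymethoxy group (future C8a), and the aryl anion thus formed at C4a attacks the ester carbonyl through a four-membered transition state so that the acyl group moves from O to C, giving the phenoxide of 22 (formal insertion of the aryne into the C–O bond of the acid). The phenoxide then closes ring C by a 6-endo-trig oxa-Michael addition onto the α-aryl enone, and protonation of the enolate should give 23. The closest known reaction type is the fluoride-induced coupling of 2-(trimethylsilyl)aryl triflates with α,β-unsaturated carboxylic acids to give 4-chromanones. C3 is formed without control (racemic), which is harmless because step 14 passes through the planar enolate. The step needs regioselective addition to the aryne, secured by the inductively withdrawing oxygen substituent beside C4a (the usual preference of 3-alkoxyarynes for attack at the distal carbon), and acyl migration in preference to protonation or conjugate addition of the aryl anion, favoured by the aprotic medium and the high temperature. Ene reactions of the aryne with the prenyl groups should be outrun by the anionic nucleophile, which is present in excess.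

Step 14
Reactants: 23 rac-5,7-bis(methoxymethoxy)-3-[2-methoxy-4-(methoxymethoxy)-3-(3-methylbut-2-en-1-yl)phenyl]-6-(3-methylbut-2-en-1-yl)-2,3-dihydro-4H-chromen-4-one
Product: 25 (3R)-3-hydroxy-5,7-bis(methoxymethoxy)-3-[2-methoxy-4-(methoxymethoxy)-3-(3-methylbut-2-en-1-yl)phenyl]-6-(3-methylbut-2-en-1-yl)-2,3-dihydro-4H-chromen-4-one, via sodium enolate 24 (not isolated)
Conditions: NaN(SiMe3)2, THF, −78 °C; (+)-[(8,8-dichlorocamphoryl)sulfonyl]oxaziridine, −78 to −40 °C; AcOH
Reagents that add atoms: (+)-[(8,8-dichlorocamphoryl)sulfonyl]oxaziridine, CC1(C)[C@@H]2CC[C@]13CS(=O)(=O)[N@]4O[C@@]34C2(Cl)Cl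
Why: Davis oxidation, in which the planar, ring-constrained enolate 24 attacks the oxaziridine oxygen and the camphor skeleton of the reagent differentiates the two enolate faces (reagent control) to set the C3 carbinol as R, as precedented for 3-substituted chroman-4-one enolates.

Step 15
Reactants: 25 (3R)-3-hydroxy-5,7-bis(methoxymethoxy)-3-[2-methoxy-4-(methoxymethoxy)-3-(3-methylbut-2-en-1-yl)phenyl]-6-(3-methylbut-2-en-1-yl)-2,3-dihydro-4H-chromen-4-one
Product: 26 (3R)-3,5,7-trihydroxy-3-[4-hydroxy-2-methoxy-3-(3-methylbut-2-en-1-yl)phenyl]-6-(3-methylbut-2-en-1-yl)-2,3-dihydro-4H-chromen-4-one (CNP0157505.1)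
Conditions: HCl (2 M in MeOH), 0 °C to rt, monitored closely
Reagents that add atoms: none
Why: Acid-catalysed transacetalisation to methanol removes the three aryl MOM ethers under conditions mild enough to spare the prenyl groups and the tertiary α-ketol, whose stereocentre has no α-hydrogen and cannot epimerise.

**Compound list**

1 | phloroglucinol (benzene-1,3,5-triol) | Oc1cc(O)cc(O)c1 | starting material
2 | 3,5-bis(methoxymethoxy)phenol | COCOc1cc(O)cc(OCOC)c1 | intermediate
3 | [3,5-bis(methoxymethoxy)phenoxy]tri(propan-2-yl)silane | COCOc1cc(O[Si](C(C)C)(C(C)C)C(C)C)cc(OCOC)c1 | intermediate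
4 | [2,6-bis(methoxymethoxy)-4-(triisopropylsilyloxy)phenyl]lithium (not isolated) | [Li]c1c(OCOC)cc(O[Si](C(C)C)(C(C)C)C(C)C)cc1OCOC | intermediate
5 | [3,5-bis(methoxymethoxy)-4-(3-methylbut-2-en-1-yl)phenoxy]tri(propan-2-yl)silane | COCOc1cc(O[Si](C(C)C)(C(C)C)C(C)C)cc(OCOC)c1CC=C(C)C | intermediate
6 | 3,5-bis(methoxymethoxy)-4-(3-methylbut-2-en-1-yl)phenol | COCOc1cc(O)cc(OCOC)c1CC=C(C)C | intermediate
7 | 3,5-bis(methoxymethoxy)-4-(3-methylbut-2-en-1-yl)phenyl N-(propan-2-yl)carbamate | COCOc1cc(OC(=O)NC(C)C)cc(OCOC)c1CC=C(C)C | intermediate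
8 | 3,5-bis(methoxymethoxy)-4-(3-methylbut-2-en-1-yl)phenyl N-[tert-butyl(dimethyl)silyl]-N-(propan-2-yl)carbamate (not isolated) | COCOc1cc(OC(=O)N(C(C)C)[Si](C)(C)C(C)(C)C)cc(OCOC)c1CC=C(C)C | intermediate
9 | 2-lithio derivative of 8 (not isolated) | COCOc1cc(OC(=O)N(C(C)C)[Si](C)(C)C(C)(C)C)c([Li])c(OCOC)c1CC=C(C)C | intermediate
10 | 3,5-bis(methoxymethoxy)-4-(3-methylbut-2-en-1-yl)-2-(trimethylsilyl)phenyl N-[tert-butyl(dimethyl)silyl]-N-(propan-2-yl)carbamate (not isolated) | COCOc1cc(OC(=O)N(C(C)C)[Si](C)(C)C(C)(C)C)c([Si](C)(C)C)c(OCOC)c1CC=C(C)C | intermediate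
11 | 3,5-bis(methoxymethoxy)-4-(3-methylbut-2-en-1-yl)-2-(trimethylsilyl)phenyl N-(propan-2-yl)carbamate | COCOc1cc(OC(=O)NC(C)C)c([Si](C)(C)C)c(OCOC)c1CC=C(C)C | intermediate
12 | 3,5-bis(methoxymethoxy)-4-(3-methylbut-2-en-1-yl)-2-(trimethylsilyl)phenol (not isolated) | COCOc1cc(O)c([Si](C)(C)C)c(OCOC)c1CC=C(C)C | intermediate
13 | 3,5-bis(methoxymethoxy)-4-(3-methylbut-2-en-1-yl)-2-(trimethylsilyl)phenyl trifluoromethanesulfonate | COCOc1cc(OS(=O)(=O)C(F)(F)F)c([Si](C)(C)C)c(OCOC)c1CC=C(C)C | intermediate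
14 | 1-(2,4-dihydroxyphenyl)ethan-1-one | CC(=O)c1ccc(O)cc1O | starting material
15 | 1-[2,4-dihydroxy-3-(3-methylbut-2-en-1-yl)phenyl]ethan-1-one | CC(=O)c1ccc(O)c(CC=C(C)C)c1O | intermediate
16 | 1-[2-hydroxy-4-(methoxymethoxy)-3-(3-methylbut-2-en-1-yl)phenyl]ethan-1-one | CC(=O)c1ccc(OCOC)c(CC=C(C)C)c1O | intermediate
17 | 1-[2-methoxy-4-(methoxymethoxy)-3-(3-methylbut-2-en-1-yl)phenyl]ethan-1-one | CC(=O)c1ccc(OCOC)c(CC=C(C)C)c1OC | intermediate
18 | potassium 1-[2-methoxy-4-(methoxymethoxy)-3-(3-methylbut-2-en-1-yl)phenyl]ethen-1-olate (not isolated) | C=C([O-])c1ccc(OCOC)c(CC=C(C)C)c1OC.[K+] | intermediate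
19 | 1-[2-methoxy-4-(methoxymethoxy)-3-(3-methylbut-2-en-1-yl)phenyl]ethenyl trifluoromethanesulfonate | C=C(OS(=O)(=O)C(F)(F)F)c1ccc(OCOC)c(CC=C(C)C)c1OC | intermediate
20 | 2-[2-methoxy-4-(methoxymethoxy)-3-(3-methylbut-2-en-1-yl)phenyl]prop-2-enoic acid | C=C(C(=O)O)c1ccc(OCOC)c(CC=C(C)C)c1OC | intermediate
21 | 1,2-didehydro-3,5-bis(methoxymethoxy)-4-(3-methylbut-2-en-1-yl)benzene (aryne, not isolated) | COCOC1=C(CC=C(C)C)C(OCOC)=CC#C1 | intermediate
22 | 1-[6-hydroxy-2,4-bis(methoxymethoxy)-3-(3-methylbut-2-en-1-yl)phenyl]-2-[2-methoxy-4-(methoxymethoxy)-3-(3-methylbut-2-en-1-yl)phenyl]prop-2-en-1-one (not isolated) | C=C(C(=O)c1c(O)cc(OCOC)c(CC=C(C)C)c1OCOC)c1ccc(OCOC)c(CC=C(C)C)c1OC | intermediate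
23 | rac-5,7-bis(methoxymethoxy)-3-[2-methoxy-4-(methoxymethoxy)-3-(3-methylbut-2-en-1-yl)phenyl]-6-(3-methylbut-2-en-1-yl)-2,3-dihydro-4H-chromen-4-one (racemic) | COc1c(C2COc3cc(OCOC)c(CC=C(C)C)c(OCOC)c3C2=O)ccc(OCOC)c1CC=C(C)C | intermediate
24 | sodium enolate of 23 (sodium 2H-chromen-4-olate, not isolated) | COc1c(C2=C([O-])c3c(OCOC)c(CC=C(C)C)c(OCOC)cc3OC2)ccc(OCOC)c1CC=C(C)C.[Na+] | intermediate
25 | (3R)-3-hydroxy-5,7-bis(methoxymethoxy)-3-[2-methoxy-4-(methoxymethoxy)-3-(3-methylbut-2-en-1-yl)phenyl]-6-(3-methylbut-2-en-1-yl)-2,3-dihydro-4H-chromen-4-one | COc1c([C@@]2(O)COc3cc(OCOC)c(CC=C(C)C)c(OCOC)c3C2=O)ccc(OCOC)c1CC=C(C)C | intermediate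
26 | (3R)-3,5,7-trihydroxy-3-[4-hydroxy-2-methoxy-3-(3-methylbut-2-en-1-yl)phenyl]-6-(3-methylbut-2-en-1-yl)-2,3-dihydro-4H-chromen-4-one | COc1c([C@@]2(O)COc3cc(O)c(CC=C(C)C)c(O)c3C2=O)ccc(O)c1CC=C(C)C | target

**Step count**

Total steps: 15. Longest linear sequence: 10 steps (steps 1–7, then 13, 14, 15). The ring B branch runs over 8 steps (8–12, then 13–15).

**Steps most likely to fail and fallbacks**

Step 13. The aryl anion may be protonated, or add to the acrylate carbon, before the acyl group migrates. Acid 20 may also oligomerise at the temperature needed, or the aryne may be consumed by ene reaction with a prenyl group. The fallback builds the same C4–C4a bond by a photochemical acyl shift instead of an aryne. It sets out from phenol 6 and acid 20. Esterification (EDC·HCl, DMAP, CH2Cl2, 0 °C) should give 3,5-bis(methoxymethoxy)-4-(3-methylbut-2-en-1-yl)phenyl 2-[2-methoxy-4-(methoxymethoxy)-3-(3-methylbut-2-en-1-yl)phenyl]prop-2-enoate F1. Irradiation at 254 nm in degassed MeCN should bring about a photo-Fries rearrangement to one of the two equivalent ortho carbons (the para position is blocked by the prenyl group) and give hydroxy enone 22. K2CO3 in MeOH then closes ring C, and the route is rejoined at 23.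

Step 14. Facial discrimination by the oxaziridine may be poor on this aryl-substituted, tetrasubstituted enolate, and the enolate may partly ring-open by β-elimination of the phenoxide. The fallback replaces reagent control by resolution and sets out from 23. Enolate 24 (KN(SiMe3)2, THF, −78 °C) is oxidised with racemic trans-3-phenyl-2-(phenylsulfonyl)oxaziridine, which should give 25 together with its enantiomer, (3S)-3-hydroxy-5,7-bis(methoxymethoxy)-3-[2-methoxy-4-(methoxymethoxy)-3-(3-methylbut-2-en-1-yl)phenyl]-6-(3-methylbut-2-en-1-yl)-2,3-dihydro-4H-chromen-4-one F2. Preparative SFC on a chiral stationary phase separates the two, and the route is rejoined at 25.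

Step 15. Acid may cyclise a prenyl group onto a neighbouring free phenol or dehydrate the tertiary alcohol towards the isoflavone before all three acetals are gone. The fallback moves the acid step ahead of the carbinol and ends with fluoride; it sets out from 23.
- HCl in MeOH removes the MOM groups while no tertiary alcohol is present, giving rac-5,7-dihydroxy-3-[4-hydroxy-2-methoxy-3-(3-methylbut-2-en-1-yl)phenyl]-6-(3-methylbut-2-en-1-yl)-2,3-dihydro-4H-chromen-4-one F3.
- TBSOTf and 2,6-lutidine in CH2Cl2 should give the tris(tert-butyldimethylsilyl) ether F4.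
- NaN(SiMe3)2 at −78 °C forms its sodium enolate F5, which is hydroxylated with the reagent of step 14 to the (3R)-3-hydroxy tris(silyl) ether F6.
- Bu4NF buffered with AcOH in THF at 0 °C removes the silyl groups under near-neutral conditions, and the route is rejoined at 26.

**Further compounds**

F1 | step 13 | 3,5-bis(methoxymethoxy)-4-(3-methylbut-2-en-1-yl)phenyl 2-[2-methoxy-4-(methoxymethoxy)-3-(3-methylbut-2-en-1-yl)phenyl]prop-2-enoate | C=C(C(=O)Oc1cc(OCOC)c(CC=C(C)C)c(OCOC)c1)c1ccc(OCOC)c(CC=C(C)C)c1OC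
F2 | step 14 | (3S)-3-hydroxy-5,7-bis(methoxymethoxy)-3-[2-methoxy-4-(methoxymethoxy)-3-(3-methylbut-2-en-1-yl)phenyl]-6-(3-methylbut-2-en-1-yl)-2,3-dihydro-4H-chromen-4-one | COc1c([C@]2(O)COc3cc(OCOC)c(CC=C(C)C)c(OCOC)c3C2=O)ccc(OCOC)c1CC=C(C)C
F3 | step 15 | rac-5,7-dihydroxy-3-[4-hydroxy-2-methoxy-3-(3-methylbut-2-en-1-yl)phenyl]-6-(3-methylbut-2-en-1-yl)-2,3-dihydro-4H-chromen-4-one | COc1c(C2COc3cc(O)c(CC=C(C)C)c(O)c3C2=O)ccc(O)c1CC=C(C)C
F4 | step 15 | rac-5,7-bis[tert-butyl(dimethyl)silyloxy]-3-{4-[tert-butyl(dimethyl)silyloxy]-2-methoxy-3-(3-methylbut-2-en-1-yl)phenyl}-6-(3-methylbut-2-en-1-yl)-2,3-dihydro-4H-chromen-4-one | COc1c(C2COc3cc(O[Si](C)(C)C(C)(C)C)c(CC=C(C)C)c(O[Si](C)(C)C(C)(C)C)c3C2=O)ccc(O[Si](C)(C)C(C)(C)C)c1CC=C(C)C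
F5 | step 15 | sodium enolate of F4 | COc1c(C2=C([O-])c3c(O[Si](C)(C)C(C)(C)C)c(CC=C(C)C)c(O[Si](C)(C)C(C)(C)C)cc3OC2)ccc(O[Si](C)(C)C(C)(C)C)c1CC=C(C)C.[Na+]
F6 | step 15 | (3R)-5,7-bis[tert-butyl(dimethyl)silyloxy]-3-{4-[tert-butyl(dimethyl)silyloxy]-2-methoxy-3-(3-methylbut-2-en-1-yl)phenyl}-3-hydroxy-6-(3-methylbut-2-en-1-yl)-2,3-dihydro-4H-chromen-4-one | COc1c([C@@]2(O)COc3cc(O[Si](C)(C)C(C)(C)C)c(CC=C(C)C)c(O[Si](C)(C)C(C)(C)C)c3C2=O)ccc(O[Si](C)(C)C(C)(C)C)c1CC=C(C)C
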